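**Strategy**

Everything rests on cutting the bond between the β-carbon of the propenoate chain and C-1 of the 3,4-dihydroxyphenyl ring. A phosphine-free Mizoroki–Heck reaction between free 4-iodocatechol and the unprotected eudesmane acrylate makes this bond, sets the E-alkene and gives the target in the last operation. It exploits the polarised terminal CH2 of the acrylate on O-3 of ring A, which outruns the hindered C4=C15 methylene, and the equatorial C3–O bond, which resists ionisation. The acrylate precursor comes without protecting groups from germacrone: asymmetric 1,10-epoxidation, transannular radical closure of rings A and B, dissolving-metal reduction, allylic hydroxylation at C3 and Mitsunobu inversion with acrylic acid.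

Key step: step 7

Assumption: germacrane/eudesmane numbering is used (C1–C10 ring carbons, C14 angular methyl, C15 methylene carbon, C11–C13 isopropyl; β is the face of C14), and germacrone is taken as a catalogue compound.

**Route**

Step 1
Reactants: 1 germacrone
Product: 2 (1R,10R)-1,10-epoxygermacra-4E,7(11)-dien-8-one
Conditions: D-fructose-derived Shi ketone (0.3 equiv), Oxone (2 KHSO5·KHSO4·K2SO4; 1.0 equiv KHSO5, slow addition), K2CO3, n-Bu4NHSO4 (cat.), MeCN–CH2(OMe)2 / aq. Na2B4O7–Na2EDTA buffer, 0 °C
Reagents that add atoms: Oxone, active component potassium peroxymonosulfate, [K+].[O-]S(=O)(=O)OO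
Why: Shi asymmetric epoxidation, in which the chiral dioxirane attacks electron-rich E-trisubstituted alkenes through a spiro transition state and should give the (R,R)-epoxide as with open-chain alkenes of the same pattern; the two planar-chiral ring conformers of 1 interconvert fast and each shows only the outer face of C1=C10, so the catalyst selects one of them (dynamic kinetic resolution, sets C1 and C10), the C7=C11 enone alkene is too electron-poor to react, and the oxidant is kept limiting because C4=C5 is the competing site.

Step 2
Reactants: 2 (1R,10R)-1,10-epoxygermacra-4E,7(11)-dien-8-one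
Product: 3 1β-hydroxyeudesma-4(15),7(11)-dien-8-one
Conditions: Cp2TiCl2 (2.5 equiv), Mn dust (8 equiv), dry degassed THF, rt; 1 M HCl work-up
Reagents that add atoms: none
Why: Nugent–RajanBabu epoxide opening by Cp2TiCl (trivalent titanium) gives the tertiary C10 radical, which adds across the ring to C5 of the E-alkene C4=C5 in the crossed chair–chair conformer (a radical copy of the biosynthetic germacrane-to-eudesmane closure), so the retained C1–O centre fixes C10 (methyl cis to O-1) and C5 (H anti to the methyl, trans-decalin), and the C4 radical is trapped by a second Cp2TiCl and loses hydride from its methyl group to give the exocyclic C4=C15 alkene under dry conditions.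

Step 3
Reactants: 3 1β-hydroxyeudesma-4(15),7(11)-dien-8-one
Product: 5 eudesm-4(15)-ene-1β,8α-diol, via saturated 8-ketone 4 (not isolated)
Conditions: Li (excess), NH3(l)–THF, EtOH, −78 to −33 °C; solid NH4Cl
Reagents that add atoms: none
Why: Dissolving-metal reduction first turns the tetrasubstituted enone into ketone 4, with axial protonation of C7 from the α face (isopropyl equatorial, also the thermodynamic result), and then reduces the ketone through its ketyl to the more stable equatorial 8α-alcohol, which hydride reagents should not give because the angular methyl blocks the β face, while the isolated C4=C15 alkene is left alone.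

Step 4
Reactants: 5 eudesm-4(15)-ene-1β,8α-diol
Product: 6 eudesm-4(15)-ene-1β,3α,8α-triol
Conditions: SeO2 (0.3 equiv), t-BuOOH (2 equiv, in decane), CH2Cl2, 0 °C to rt
Reagents that add atoms: tert-butyl hydroperoxide, CC(C)(C)OO (terminal oxygen source); selenium dioxide, O=[Se]=O (passes the oxygen on)
Why: Catalytic SeO2 allylic hydroxylation (ene reaction at C15 with removal of the axial 3α-hydrogen, then [2,3]-sigmatropic shift) prefers the CH2 group C3 over the methine C5, restores the exocyclic alkene and should deliver oxygen axially to give the 3α-alcohol, as is usual for methylenecyclohexanes locked in a chair, while the saturated alcohols are inert.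

Step 5
Reactants: 6 eudesm-4(15)-ene-1β,3α,8α-triol; 7 acrylic acid (1.3 equiv)
Product: 8 1β,8α-dihydroxyeudesm-4(15)-en-3β-yl acrylate
Conditions: PPh3 (1.3 equiv), DIAD (1.3 equiv), toluene–THF, −20 °C to rt
Reagents that add atoms: none
Why: Mitsunobu esterification with inversion, in which the axial allylic 3α-oxyphosphonium ion is displaced by acrylate from the open equatorial β side to set the 3β (S) configuration, whereas displacement at C1 (neopentyl) and at C8 (menthol-like, backside covered by the axial angular methyl) should be far slower, so the triol needs no protection.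

Step 6
Reactants: 9 4-iodoveratrole
Product: 11 4-iodocatechol, via cyclic bromoborate 10 (not isolated)
Conditions: BBr3 (1.5 equiv), CH2Cl2, −78 °C to rt; then H2O
Reagents that add atoms: boron tribromide, BrB(Br)Br (boron and bromine stay only in intermediate 10)
Why: Lewis-acid ether cleavage, in which BBr3 binds each methoxy oxygen, bromide removes the methyl group by SN2 and water hydrolyses the cyclic borate 10 to the catechol without touching the aryl iodide.

Step 7
Reactants: 8 1β,8α-dihydroxyeudesm-4(15)-en-3β-yl acrylate; 11 4-iodocatechol (1.2 equiv)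
Product: 12 1β,8α-dihydroxyeudesm-4(15)-en-3β-yl (E)-caffeate (target)
Conditions: Pd(OAc)2 (10 mol %), n-Bu4NCl (1 equiv), NaHCO3 (2.5 equiv), degassed DMF, argon, 50 °C
Reagents that add atoms: none
Why: Mizoroki–Heck reaction under phosphine-free Jeffery conditions: zerovalent palladium formed from Pd(OAc)2 inserts into the C–I bond of 11, the aryl–palladium species adds syn across the acrylate C=C of 8 with the aryl group going to the terminal CH2 carbon (the new C–C bond), and bond rotation followed by syn β-hydride elimination releases the cinnamate while NaHCO3 takes up HI. The closest known reaction type is the Heck arylation of acrylate esters with iodophenols. No ring is closed and no stereocentre is made; the E geometry follows from the less crowded conformer in the syn β-hydride elimination, and the six stereocentres of 8 are not touched. Selectivity between the two alkenes is secured by the substrate, since the acrylate is monosubstituted and polarised whereas C4=C15 is 1,1-disubstituted, unactivated and flanked by C3 and C5. Ionisation of the allylic C3–O bond by zerovalent palladium is held back because that bond is equatorial on the rigid trans-decalin and lies near the nodal plane of the C4=C15 π bond, no phosphine is present, and the aryl iodide is the faster partner for oxidative addition. Hydrogen carbonate is too weak a base to form the catecholate, so with air excluded the free catechol and the two secondary alcohols should pass unchanged and the product is the target itself.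

**Compound list**

1 | germacrone, (1(10)E,4E)-germacra-1(10),4,7(11)-trien-8-one | C/C1=C\CC/C(C)=C/CC(=C(C)C)C(=O)C1 | starting material
2 | (1R,10R)-1,10-epoxygermacra-4E,7(11)-dien-8-one | C[C@@]12CC(=O)C(=C(C)C)C/C=C(\C)CC[C@H]1O2 | intermediate
3 | (1R,5S,10R)-1β-hydroxyeudesma-4(15),7(11)-dien-8-one | C=C1CC[C@@H](O)[C@]2(C)CC(=O)C(=C(C)C)C[C@@H]12 | intermediate
4 | (1R,5S,7R,10R)-1β-hydroxyeudesm-4(15)-en-8-one (7β-isopropyl; not isolated) | C=C1CC[C@@H](O)[C@]2(C)CC(=O)[C@@H](C(C)C)C[C@@H]12 | intermediate
5 | (1R,5S,7R,8S,10R)-eudesm-4(15)-ene-1β,8α-diol | C=C1CC[C@@H](O)[C@]2(C)C[C@H](O)[C@@H](C(C)C)C[C@@H]12 | intermediate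
6 | (1R,3R,5S,7R,8S,10R)-eudesm-4(15)-ene-1β,3α,8α-triol | C=C1[C@H](O)C[C@@H](O)[C@]2(C)C[C@H](O)[C@@H](C(C)C)C[C@@H]12 | intermediate
7 | acrylic acid | C=CC(=O)O | starting material
8 | (1R,3S,5S,7R,8S,10R)-1β,8α-dihydroxyeudesm-4(15)-en-3β-yl acrylate | C=C1[C@@H](OC(=O)C=C)C[C@@H](O)[C@]2(C)C[C@H](O)[C@@H](C(C)C)C[C@@H]12 | intermediate
9 | 4-iodoveratrole (4-iodo-1,2-dimethoxybenzene) | COc1ccc(I)cc1OC | starting material
10 | 2-bromo-5-iodo-1,3,2-benzodioxaborole (not isolated) | BrB1Oc2ccc(I)cc2O1 | intermediate
11 | 4-iodocatechol (4-iodobenzene-1,2-diol) | Oc1ccc(I)cc1O | intermediate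
12 | (1R,3S,5S,7R,8S,10R)-1β,8α-dihydroxyeudesm-4(15)-en-3β-yl (E)-3-(3,4-dihydroxyphenyl)prop-2-enoate | C=C1[C@@H](OC(=O)/C=C/c2ccc(O)c(O)c2)C[C@@H](O)[C@]2(C)C[C@H](O)[C@@H](C(C)C)C[C@@H]12 | target

**Step count**

Total step count: 7. Longest linear sequence: 6 (steps 1–5 and 7).

**Steps most likely to fail**

**Step 1.**
- Site selectivity between the C1=C10 and C4=C5 alkenes may be poor.
- The catalyst may discriminate too weakly between the interconverting ring conformers.
- The buffer may open the new epoxide by deprotonation at the acidic C9 position.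

The fallback gives up catalyst control and resolves later. It sets out from 1, which m-CPBA (NaHCO3, CH2Cl2, 0 °C) should convert into racemic 1,10-epoxygermacrone F1. The conditions of steps 2 and 3 then lead through racemic hydroxy dienone F2 and racemic saturated ketone F3 (not isolated) to racemic diol F4. Ring B of the diol is a menthol-type carbinol. Candida rugosa lipase with vinyl acetate (t-BuOMe, 30 °C) should therefore acetylate the (8R)-enantiomer to the enantiomeric diol 8-acetate F5 and leave the (8S)-diol untouched. Chromatography brings the route back at 5.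

**Step 5.**
- The carboxylate may attack C15 with allylic transposition, because the axial leaving group is well aligned with the π bond.
- A second hydroxyl group may be activated in competition.
- Step 4 may deliver oxygen with less axial preference than expected.

The fallback sets the C3 centre by reduction instead of displacement and is independent of the C3 configuration of 6. It sets out from 6, whose allylic alcohol alone should be oxidised by MnO2 (CH2Cl2, rt) to 1β,8α-dihydroxyeudesm-4(15)-en-3-one F6. Luche reduction (NaBH4, CeCl3·7H2O, MeOH, −78 °C) should deliver hydride axially from the α face to give eudesm-4(15)-ene-1β,3β,8α-triol F7. Acryloyl chloride (1.05 equiv, 2,4,6-collidine, CH2Cl2, −78 to −40 °C) should then acylate the least hindered, allylic 3β-hydroxyl. The route is rejoined at 8.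

**Step 7.**
- The catechol may bind or be oxidised by palladium and stall the cycle.
- Zerovalent palladium may ionise the allylic ester.
- A palladium hydride may move the exocyclic alkene into the ring.

The fallback forms the same bond by an oxidative boron-Heck reaction, in which palladium rests in the divalent state and the catechol is masked. It sets out from 11, which TBSCl and imidazole (DMF, rt) should convert into 4-iodo-1,2-bis(tert-butyldimethylsilyloxy)benzene F8. Treatment with n-BuLi (THF, −78 °C), then B(OiPr)3 and aqueous NH4Cl should give 3,4-bis(tert-butyldimethylsilyloxy)phenylboronic acid F9. Coupling with 8 (Pd(OAc)2 5 mol %, 2,9-dimethyl-1,10-phenanthroline, O2 1 atm, N-methylmorpholine, MeCN, rt) should give the bis-TBS ether of the target F10. Et3N·3HF (THF, 0 °C) removes the aryl silyl ethers and the route is rejoined at 12.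

**Further compounds**

F1 | step 1 | racemic 1,10-epoxygermacrone (both enantiomers written) | C[C@@]12CC(=O)C(=C(C)C)C/C=C(\C)CC[C@H]1O2.C[C@]12CC(=O)C(=C(C)C)C/C=C(\C)CC[C@@H]1O2
F2 | step 1 | racemic 1β-hydroxyeudesma-4(15),7(11)-dien-8-one (both enantiomers written) | C=C1CC[C@@H](O)[C@]2(C)CC(=O)C(=C(C)C)C[C@@H]12.C=C1CC[C@H](O)[C@@]2(C)CC(=O)C(=C(C)C)C[C@H]12
F3 | step 1 | racemic 1β-hydroxyeudesm-4(15)-en-8-one (both enantiomers written, not isolated) | C=C1CC[C@@H](O)[C@]2(C)CC(=O)[C@@H](C(C)C)C[C@@H]12.C=C1CC[C@H](O)[C@@]2(C)CC(=O)[C@H](C(C)C)C[C@H]12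
F4 | step 1 | racemic eudesm-4(15)-ene-1β,8α-diol (both enantiomers written) | C=C1CC[C@@H](O)[C@]2(C)C[C@H](O)[C@@H](C(C)C)C[C@@H]12.C=C1CC[C@H](O)[C@@]2(C)C[C@@H](O)[C@H](C(C)C)C[C@H]12
F5 | step 1 | 8-acetate of the enantiomeric diol, (1S,5R,7S,8R,10S) | C=C1CC[C@H](O)[C@@]2(C)C[C@@H](OC(C)=O)[C@H](C(C)C)C[C@H]12
F6 | step 5 | 1β,8α-dihydroxyeudesm-4(15)-en-3-one | C=C1C(=O)C[C@@H](O)[C@]2(C)C[C@H](O)[C@@H](C(C)C)C[C@@H]12
F7 | step 5 | eudesm-4(15)-ene-1β,3β,8α-triol | C=C1[C@@H](O)C[C@@H](O)[C@]2(C)C[C@H](O)[C@@H](C(C)C)C[C@@H]12
F8 | step 7 | 4-iodo-1,2-bis(tert-butyldimethylsilyloxy)benzene | CC(C)(C)[Si](C)(C)Oc1ccc(I)cc1O[Si](C)(C)C(C)(C)C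
F9 | step 7 | 3,4-bis(tert-butyldimethylsilyloxy)phenylboronic acid | CC(C)(C)[Si](C)(C)Oc1ccc(B(O)O)cc1O[Si](C)(C)C(C)(C)C
F10 | step 7 | bis-TBS ether of the target | C=C1[C@@H](OC(=O)/C=C/c2ccc(O[Si](C)(C)C(C)(C)C)c(O[Si](C)(C)C(C)(C)C)c2)C[C@@H](O)[C@]2(C)C[C@H](O)[C@@H](C(C)C)C[C@@H]12
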